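## Retrosynthetic overview

- Feature: two identical 5,7-dimethoxycoumarin units are joined through C8 to a 1,4-dimethylcyclohex-3-ene, one directly at C2 and one through an E-vinyl group at C1. Each pyranone ring (O1, C2, C3, C4) can be cut at C3=C4 and at the O1–C2 ester bond, leaving a phenol on C8a and a formyl carbon (C4) on C4a.
- Target ⇒ bis(salicylaldehyde) 13 + two Ph3P=CHCO2Et (twofold Wittig olefination–lactonisation; both pyranone rings are closed last, together).
- 13 ⇒ bis(phenol) 11 (twofold ortho-formylation) ⇒ bis(allyl ether) 10 ⇒ aldehyde 7 + benzylic phosphonate 9 (E-selective Horner–Wadsworth–Emmons reaction at the styryl C=C).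
- 7 ⇒ aryl diene 5 + methacrolein 6 (catalytic enantioselective endo Diels–Alder; the cyclohexene ring is formed first, through bonds C1–C2 and C5–C6, with both stereocentres).
- 5 and 9 ⇒ one O-allyl salicylaldehyde 2, made from 2-hydroxy-4,6-dimethoxybenzaldehyde 1. Ring order: cyclohexene, then the two pyranones.

Key step: step 10

Assumptions:
- The cyclohexene is numbered C1 (quaternary; methyl and styryl), C2 (aryl), C3=C4 (methyl on C4), C5, C6. With this numbering the target is (1R,2R), and the C2 aryl group is cis to the C1 styryl group.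
- The sense of induction in step 4 is taken from the accepted binding model of 2-substituted acroleins on the cationic oxazaborolidine. If the sense proves opposite, the (R)-catalyst is used instead.

## Route

Step 1
Reactants: 1 2-hydroxy-4,6-dimethoxybenzaldehyde
Product: 2 2-(allyloxy)-4,6-dimethoxybenzaldehyde
Conditions: allyl bromide, K2CO3, DMF, 60 °C
Reagents that add atoms: allyl bromide, C=CCBr
Why: Williamson O-alkylation of the phenoxide; the allyl ether tolerates the later bases, hydride and Lewis acids and can be removed under neutral conditions that spare the acid-sensitive electron-rich styrene.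

Step 2
Reactants: 3 3-chloro-2-methylprop-1-ene
Product: 4 diethyl (2-methylprop-2-en-1-yl)phosphonate
Conditions: P(OEt)3 (neat), NaI (cat.), 130 °C, sealed tube
Reagents that add atoms: triethyl phosphite, CCOP(OCC)OCC
Why: Michaelis–Arbuzov reaction of a reactive allylic chloride, with iodide exchange speeding up the alkylation of phosphorus.

Step 3
Reactants: 4 diethyl (2-methylprop-2-en-1-yl)phosphonate; 2 2-(allyloxy)-4,6-dimethoxybenzaldehyde
Product: 5 1-(allyloxy)-3,5-dimethoxy-2-[(1E)-3-methylbuta-1,3-dien-1-yl]benzene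
Conditions: 4, n-BuLi, THF, −78 °C; then 2, HMPA, −78 °C → rt
Reagents that add atoms: none
Why: Horner–Wadsworth–Emmons olefination with a lithiated allylic phosphonate, which attacks the non-enolisable aldehyde through its α-carbon and eliminates to the E-1,3-diene.

Step 4
Reactants: 5 1-(allyloxy)-3,5-dimethoxy-2-[(1E)-3-methylbuta-1,3-dien-1-yl]benzene; 6 methacrolein (2-methylprop-2-enal)
Product: 7 (1S,2S)-2-[2-(allyloxy)-4,6-dimethoxyphenyl]-1,4-dimethylcyclohex-3-ene-1-carbaldehyde (aryl cis to formyl)
Conditions: (S)-1-(2-methylphenyl)-3,3-diphenyltetrahydro-1H,3H-pyrrolo[1,2-c][1,3,2]oxazaborole (20 mol %), Tf2NH (17 mol %), 6 (5 equiv), CH2Cl2, −78 → −20 °C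
Reagents that add atoms: none
Why: Enantioselective Diels–Alder reaction catalysed by a chiral cationic oxazaborolidine, in which the 1-aryl and 3-methyl groups of the diene both direct its aryl-bearing terminus to the α-carbon of the enal, the endo transition state (formyl under the diene) places aryl and formyl cis at C2 and C1, and the s-trans enal, held on boron by B–O coordination and a formyl C–H···O contact and shielded on one face by a catalyst phenyl group, is attacked at the Re face of its α-carbon, which sets C1 as S.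

Step 5
Reactants: 2 2-(allyloxy)-4,6-dimethoxybenzaldehyde
Product: 8 [2-(allyloxy)-4,6-dimethoxyphenyl]methanol
Conditions: NaBH4, MeOH, 0 °C
Reagents that add atoms: none
Why: Borohydride reduction of an aryl aldehyde; the allyl ether and the arene are inert.

Step 6
Reactants: 8 [2-(allyloxy)-4,6-dimethoxyphenyl]methanol
Product: 9 diethyl {[2-(allyloxy)-4,6-dimethoxyphenyl]methyl}phosphonate
Conditions: P(OEt)3, ZnI2, THF, reflux
Reagents that add atoms: triethyl phosphite, CCOP(OCC)OCC
Why: ZnI2-mediated direct conversion of an electron-rich benzylic alcohol into its phosphonate (an Arbuzov-type process through the benzylic phosphite), which avoids the unstable 2,4,6-trialkoxybenzyl halide.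

Step 7
Reactants: 9 diethyl {[2-(allyloxy)-4,6-dimethoxyphenyl]methyl}phosphonate; 7 (1S,2S)-2-[2-(allyloxy)-4,6-dimethoxyphenyl]-1,4-dimethylcyclohex-3-ene-1-carbaldehyde
Product: 10 1-(allyloxy)-2-[(E)-2-{(1R,2R)-2-[2-(allyloxy)-4,6-dimethoxyphenyl]-1,4-dimethylcyclohex-3-en-1-yl}ethenyl]-3,5-dimethoxybenzene
Conditions: 9, NaH, 15-crown-5, THF, 0 °C; then 7, 0 → 50 °C
Reagents that add atoms: none
Why: Horner–Wadsworth–Emmons olefination of a non-enolisable α-quaternary aldehyde with a benzylic phosphonate anion, which should give the E-styrene under thermodynamic control and cannot epimerise C1 (the descriptors change only because the ligand priorities change).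

Step 8
Reactants: 10 bis(allyl ether) of step 7
Product: 11 2-[(E)-2-{(1R,2R)-2-(2-hydroxy-4,6-dimethoxyphenyl)-1,4-dimethylcyclohex-3-en-1-yl}ethenyl]-3,5-dimethoxyphenol
Conditions: Pd(PPh3)4 (5 mol %), morpholine, THF, rt
Reagents that add atoms: none
Why: Tsuji–Trost deallylation, in which zerovalent palladium ionises each aryl allyl ether to a π-allyl complex that morpholine captures, under neutral conditions that leave the styrene and the ring alkene untouched.

Step 9
Reactants: 11 bis(phenol) of step 8
Product: 13 3-[(E)-2-{(1R,2R)-2-(3-formyl-2-hydroxy-4,6-dimethoxyphenyl)-1,4-dimethylcyclohex-3-en-1-yl}ethenyl]-2-hydroxy-4,6-dimethoxybenzaldehyde, via bis(salicyl alcohol) 12 (not isolated)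
Conditions: MgCl2, Et3N, (CH2O)n, MeCN, reflux; mild aqueous acid work-up
Reagents that add atoms: paraformaldehyde (as formaldehyde), C=O
Why: Magnesium-mediated ortho-formylation (Casnati–Skattebøl), in which each magnesium phenoxide delivers formaldehyde to its only free ortho position and the resulting benzylic alkoxide is oxidised by hydride transfer to a second formaldehyde, so the position para to the hydroxyl between the two methoxy groups is not touched.

Step 10
Reactants: 13 bis(salicylaldehyde) of step 9; 14 ethyl (triphenylphosphoranylidene)acetate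
Product: 16 CNP0164660.2, 8-[(E)-2-{(1R,2R)-2-(5,7-dimethoxy-2-oxo-2H-chromen-8-yl)-1,4-dimethylcyclohex-3-en-1-yl}ethenyl]-5,7-dimethoxy-2H-chromen-2-one, via bis(ethyl 2-hydroxycinnamate) 15 (not isolated)
Conditions: 14 (3 equiv), PhNEt2, reflux (about 215 °C), argon
Reagents that add atoms: none
Why: Each formyl group undergoes Wittig olefination with the stabilised ylide (oxaphosphetane, loss of Ph3PO) to an ethyl 2-hydroxycinnamate, which forms C3–C4; in refluxing N,N-diethylaniline the E ester equilibrates with the Z isomer, whose ester carbonyl lies beside the phenol, and intramolecular transesterification expels ethanol and forms O1–C2. The closest known reaction is the classical coumarin synthesis from salicylaldehydes and Ph3P=CHCO2Et in hot N,N-diethylaniline, which is established for 3-substituted 2-hydroxy-4,6-dimethoxybenzaldehydes. Each pyranone ring closes by 6-exo-trig lactonisation of the phenol oxygen onto the ester carbonyl after the intermolecular olefination, once on each arene. No stereocentre is created; C1 is quaternary and C2 carries no acidifying group, so both are expected to persist, and the E-styryl and ring alkenes are inert to the ylide. The step needs only chemo- and regioselectivity, and the two ortho-hydroxy aldehyde pairs supply it: the ylide reacts only at the formyl groups and only the phenol next to each new cinnamate can lactonise, which gives the 8-substituted 5,7-dimethoxycoumarin pattern twice.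

## Compound list

1 | 2-hydroxy-4,6-dimethoxybenzaldehyde | COc1cc(O)c(C=O)c(OC)c1 | starting material
2 | 2-(allyloxy)-4,6-dimethoxybenzaldehyde | O=Cc1c(OCC=C)cc(OC)cc1OC | intermediate
3 | 3-chloro-2-methylprop-1-ene | C=C(C)CCl | starting material
4 | diethyl (2-methylprop-2-en-1-yl)phosphonate | C=C(C)CP(=O)(OCC)OCC | intermediate
5 | 1-(allyloxy)-3,5-dimethoxy-2-[(1E)-3-methylbuta-1,3-dien-1-yl]benzene | COc1cc(OCC=C)c(/C=C/C(C)=C)c(OC)c1 | intermediate
6 | methacrolein (2-methylprop-2-enal) | C=C(C)C=O | starting material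
7 | (1S,2S)-2-[2-(allyloxy)-4,6-dimethoxyphenyl]-1,4-dimethylcyclohex-3-ene-1-carbaldehyde | O=C[C@@]1(C)CCC(C)=C[C@H]1c1c(OCC=C)cc(OC)cc1OC | intermediate
8 | [2-(allyloxy)-4,6-dimethoxyphenyl]methanol | OCc1c(OCC=C)cc(OC)cc1OC | intermediate
9 | diethyl {[2-(allyloxy)-4,6-dimethoxyphenyl]methyl}phosphonate | CCOP(=O)(Cc1c(OCC=C)cc(OC)cc1OC)OCC | intermediate
10 | 1-(allyloxy)-2-[(E)-2-{(1R,2R)-2-[2-(allyloxy)-4,6-dimethoxyphenyl]-1,4-dimethylcyclohex-3-en-1-yl}ethenyl]-3,5-dimethoxybenzene | COc1cc(OC)cc(OCC=C)c1/C=C/[C@@]1(C)CCC(C)=C[C@H]1c1c(OC)cc(OC)cc1OCC=C | intermediate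
11 | 2-[(E)-2-{(1R,2R)-2-(2-hydroxy-4,6-dimethoxyphenyl)-1,4-dimethylcyclohex-3-en-1-yl}ethenyl]-3,5-dimethoxyphenol | COc1cc(OC)cc(O)c1/C=C/[C@@]1(C)CCC(C)=C[C@H]1c1c(OC)cc(OC)cc1O | intermediate
12 | 2-(hydroxymethyl)-6-[(E)-2-{(1R,2R)-2-[2-hydroxy-3-(hydroxymethyl)-4,6-dimethoxyphenyl]-1,4-dimethylcyclohex-3-en-1-yl}ethenyl]-3,5-dimethoxyphenol (bis(salicyl alcohol), present as its magnesium salt) | COc1cc(OC)c(CO)c(O)c1/C=C/[C@@]1(C)CCC(C)=C[C@H]1c1c(OC)cc(OC)c(CO)c1O | intermediate (not isolated)
13 | 3-[(E)-2-{(1R,2R)-2-(3-formyl-2-hydroxy-4,6-dimethoxyphenyl)-1,4-dimethylcyclohex-3-en-1-yl}ethenyl]-2-hydroxy-4,6-dimethoxybenzaldehyde | COc1cc(OC)c(C=O)c(O)c1/C=C/[C@@]1(C)CCC(C)=C[C@H]1c1c(OC)cc(OC)c(C=O)c1O | intermediate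
14 | ethyl (triphenylphosphoranylidene)acetate | CCOC(=O)C=P(c1ccccc1)(c1ccccc1)c1ccccc1 | starting material
15 | bis(ethyl (E)-2-hydroxycinnamate) from 13, the diethyl ester with an ethyl (E)-propenoate arm in place of each formyl group | COc1cc(OC)c(/C=C/C(=O)OCC)c(O)c1/C=C/[C@@]1(C)CCC(C)=C[C@H]1c1c(OC)cc(OC)c(/C=C/C(=O)OCC)c1O | intermediate (not isolated)
16 | CNP0164660.2, 8-[(E)-2-{(1R,2R)-2-(5,7-dimethoxy-2-oxo-2H-chromen-8-yl)-1,4-dimethylcyclohex-3-en-1-yl}ethenyl]-5,7-dimethoxy-2H-chromen-2-one | COc1cc(OC)c2ccc(=O)oc2c1/C=C/[C@@]1(C)CCC(C)=C[C@H]1c1c(OC)cc(OC)c2ccc(=O)oc12 | target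

## Step count and risks

Total step count: 10. Longest linear sequence: 7 steps (steps 1, 3, 4, 7, 8, 9, 10, from compound 1).

Steps most likely to fail:

1. Step 4. The strongly acidic cationic catalyst may trigger oligomerisation of the electron-rich aryl diene, or the hindered diene may erode the facial and endo/exo discrimination. The fallback sets out from 5 and 6 and comes back at 7. A thermal cycloaddition (toluene, 110 °C, sealed tube, BHT) should give the racemic cis aldehyde F1 after separation from any trans isomer. Condensation with (1R,2R)-N,N'-dimethyl-1,2-diphenylethane-1,2-diamine (CH2Cl2, molecular sieves, rt) converts the racemate into two diastereomeric imidazolidines without creating a stereocentre at the aminal carbon. The imidazolidine of the (1S,2S)-aldehyde F2 is separated by chromatography and hydrolysed with dilute aqueous acid to 7.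

2. Step 10. At about 215 °C the E-to-Z isomerisation and lactonisation may stay incomplete at one of the two sites, or prolonged heating may cause homolysis and re-closure of the doubly allylic and benzylic C1–C2 bond, which would epimerise the core. The fallback sets out from 13 and comes back at 16. With (triphenylphosphoranylidene)ketene, Ph3P=C=C=O, in toluene at 110 °C, each phenol adds across the ketene to give the bis(aryl phosphoranylideneacetate) F3, not isolated. Intramolecular Wittig reaction with the neighbouring formyl group then closes each pyranone ring in the cis geometry directly, so the order of bond formation is reversed (O1–C2 first, then C3=C4) and no alkene isomerisation or high temperature is needed.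

3. Step 7. Carbonyl addition of the bulky di-ortho-substituted benzylic anion to the neopentyl aldehyde, or collapse of the adduct to the alkene, may be too slow. The fallback sets out from 7 and comes back at 11. Boryl olefination of 7 with Cl2CHB(pin), CrCl2 and LiI in THF should give the (E)-alkenyl pinacol boronate F4. Commercial 3,5-dimethoxyphenol (COc1cc(O)cc(OC)c1) is iodinated ortho to the hydroxyl with N-iodosuccinimide to 2-iodo-3,5-dimethoxyphenol F5, separated from the 4-iodo isomer if it forms. Suzuki–Miyaura coupling of F4 with F5 (Pd(OAc)2, SPhos, K3PO4, dioxane/water, 80 °C) should give the mono-allyl styryl phenol F6, which the Pd(PPh3)4/morpholine conditions of step 8 convert into 11. Partial loss of the allyl group during the coupling is harmless.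

Further compounds
F1 | step 4 | racemic cis-2-[2-(allyloxy)-4,6-dimethoxyphenyl]-1,4-dimethylcyclohex-3-ene-1-carbaldehyde (racemate; one enantiomer drawn) | O=C[C@@]1(C)CCC(C)=C[C@H]1c1c(OCC=C)cc(OC)cc1OC
F2 | step 4 | (4R,5R)-2-{(1S,2R)-2-[2-(allyloxy)-4,6-dimethoxyphenyl]-1,4-dimethylcyclohex-3-en-1-yl}-1,3-dimethyl-4,5-diphenylimidazolidine | CN1[C@H](c2ccccc2)[C@@H](c2ccccc2)N(C)C1[C@@]1(C)CCC(C)=C[C@H]1c1c(OCC=C)cc(OC)cc1OC
F3 | step 10 | bis[(triphenylphosphoranylidene)acetate] ester of the two phenols of 13 | COc1cc(OC)c(C=O)c(OC(=O)C=P(c2ccccc2)(c2ccccc2)c2ccccc2)c1/C=C/[C@@]1(C)CCC(C)=C[C@H]1c1c(OC)cc(OC)c(C=O)c1OC(=O)C=P(c1ccccc1)(c1ccccc1)c1ccccc1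
F4 | step 7 | 2-[(E)-2-{(1R,2R)-2-[2-(allyloxy)-4,6-dimethoxyphenyl]-1,4-dimethylcyclohex-3-en-1-yl}ethenyl]-4,4,5,5-tetramethyl-1,3,2-dioxaborolane | CC1(C)OB(/C=C/[C@@]2(C)CCC(C)=C[C@H]2c2c(OCC=C)cc(OC)cc2OC)OC1(C)C
F5 | step 7 | 2-iodo-3,5-dimethoxyphenol | COc1cc(O)c(I)c(OC)c1
F6 | step 7 | 2-[(E)-2-{(1R,2R)-2-[2-(allyloxy)-4,6-dimethoxyphenyl]-1,4-dimethylcyclohex-3-en-1-yl}ethenyl]-3,5-dimethoxyphenol | COc1cc(OC)cc(O)c1/C=C/[C@@]1(C)CCC(C)=C[C@H]1c1c(OC)cc(OC)cc1OCC=C
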